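The runs stem from a simulated flask on assumed constants; the scatter is artificial.

Start from the ratio of D to Z, which you want at two times far apart.

| setting | zeta | flask |
|---|---|---|
| L | 0.050 M | 0.050 M |
| E | 1 mM | 1.00 mM |
| remark | the very flask that is asked about, followed so far |  |
| time |  | 12 min |

zeta run (percent of the L charged)

| time / s | D / % | Z / % |
|---|---|---|
| 10.0 | 2 | 2 |
| 12.0 | 1 | 4 |
| 25.0 | 7 | 6 |
| 50.0 | 8 | 13 |
| 80.0 | 16 | 20 |

(standard deviation of a reading: 1.5 percentage points)

- percent here means L units held: one Q counts as two
- steps under discussion: L <-> Z; L <-> D; L <-> X; L + E -> G; 2 L -> Q; Z -> J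

* ratio of D to Z at 4.0 s
* ratio of D to Z at 12 min

In this flask the ratio reads 0.500 over the first two readings and 0.800 at the last. With a scatter of 1.5 percentage points on readings this small the rise is only a hint. But if Z can go back to L, the earliest readings lie nearest the start, so for 4.0 s I commit to about 0.500.

The time 12 min is far longer than the 80.0 s followed so far. So suppose that L ⇌ Z stands in balance (a pre-equilibrium) and that D, once made, stays. Then L and Z form one pool, and D draws on the L in it. The last reading, taking c_L as what D and Z leave of the charge, gives the free share, the part of c_L + c_Z that stands as L: 0.762.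

The rise of D up to the last reading, taken against the whole charge, gives a rough rate constant of about 0.00200 s⁻¹, so in this reckoning the pool decays at 0.00152 s⁻¹, and after 12 min 33.4% of it is left. Leaving Z → J aside, I count D as what the pool lost and Z as the part of the remainder that is not free, so my estimate of the ratio, with the scatter of the readings in it, comes to 8.38. If E takes a slice of L at the start, that shrinks D and Z alike, so in this reckoning it cancels.

The forecast gives 0.77 at 4.0 s and 1 at 12 min, the second in its words: “I guess about 1, with wide uncertainty.” My two numbers differ from both.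

The flask gives 0.524 at 4.0 s and 8.39 at 12 min.

    L ⇌ Z (K = 0.363, k = 0.00421 s⁻¹)
    L ⇌ D (K = 102, k = 0.00215 s⁻¹)
    L ⇌ X (K = 0.410, k = 2.11 × 10⁻⁵ s⁻¹)
    L + E → G (k = 3.18 L mol⁻¹ s⁻¹)
    2 L → Q (k = 2.21 × 10⁻⁴ L mol⁻¹ s⁻¹)
    Z → J (k = 8.58 × 10⁻⁴ s⁻¹)

The half-life of Z for going back to L, 1.0 min, is short against 12 min, and at that time L and Z stand at 19.0% and 7.46%, a free share of 0.718. My reckoning with the free share 0.762 has no term in E, so it gives 8.38 for the neighbour flask with 6.0 × 10⁻⁴ M of E as well. That neighbour holds 1.20% of G against 2.00% here and gives 8.39.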